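## Retrosynthetic overview

1. Last bond: the C7–O ester, made by Yamaguchi coupling of 7-hydroxy-azaphilone 17 with the TBS-protected (2R,3R,4S) acid 22, then desilylation.
2. Key step: 2-iodoxybenzoic acid dearomatises ring A of 2-benzopyrylium 14; the C7–O bond forms by a [2,3]-sigmatropic oxygen shift in the aryloxy periodinane (15 to 16).
3. Pyran ring: triethyl orthoformate supplies C1 and closes resorcinol β-diketone 13 to the pyrylium. 13 comes from γ-acylation of the dianion of the allyl β-keto ester of (R)-3-methylcyclohexanone with arylacetic Weinreb amide 7; one Pd step then removes three allyl groups and CO2.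
4. Acid 22: (S)-2-methylbutanal plus (E)-crotylboronate (anti, Felkin), silylation, oxidative alkene cleavage.
5. Ring order: cyclohexanone and benzene rings are bought; then pyran ring (step 7, first stage); then dearomatised ring A (step 7, second stage).

Assumption: compounds 1, 8, 18 and (E)-crotylboronic acid pinacol ester are bought. C7 cannot be biased by the remote stereocentres, so it forms as a near 1:1 epimer pair and the (7S) epimer is isolated as a diastereomeric ester in step 12.

## Route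

Step 1
Reactants: 1 3,5-dihydroxy-4-methylbenzoic acid
Product: 3 3,5-bis(allyloxy)-4-methylbenzoic acid, via triallyl ester 2 (not isolated)
Conditions: allyl bromide (3.5 equiv), K2CO3, DMF, 60 °C; then aq. NaOH, MeOH, 60 °C; HCl to pH 2
Reagents that add atoms: allyl bromide C=CCBr; sodium hydroxide [Na+].[OH-] (one carboxyl oxygen after ester hydrolysis)
Why: Williamson O-allylation of both phenols and the carboxylate followed by saponification of the allyl ester leaves the bis(allyl ether) acid, and no stereocentre is involved.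

Step 2
Reactants: 3 3,5-bis(allyloxy)-4-methylbenzoic acid
Product: 5 1-[3,5-bis(allyloxy)-4-methylphenyl]-2-diazoethan-1-one, via acid chloride 4 (not isolated)
Conditions: (COCl)2, N,N-dimethylformamide (cat.), CH2Cl2, 0 °C to rt; evaporate; Me3SiCHN2 (2.2 equiv), THF/MeCN, 0 °C to rt
Reagents that add atoms: (trimethylsilyl)diazomethane C[Si](C)(C)C=[N+]=[N-]
Why: First stage of an Arndt–Eistert homologation, in which the acid chloride C-acylates the diazoalkane to give the α-diazoketone; no stereocentre is involved.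

Step 3
Reactants: 5 1-[3,5-bis(allyloxy)-4-methylphenyl]-2-diazoethan-1-one
Product: 7 2-[3,5-bis(allyloxy)-4-methylphenyl]-N-methoxy-N-methylacetamide, via arylketene 6 (not isolated)
Conditions: PhCO2Ag (10 mol %), Et3N, MeNH(OMe)·HCl, THF, −20 °C to rt, dark
Reagents that add atoms: N,O-dimethylhydroxylamine hydrochloride CNOC.Cl
Why: Silver-catalysed Wolff rearrangement gives the arylketene, which the hydroxylamine traps as the Weinreb amide; no stereocentre is involved.

Step 4
Reactants: 8 (R)-3-methylcyclohexan-1-one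
Product: 9 allyl (1RS,4R)-4-methyl-2-oxocyclohexane-1-carboxylate
Conditions: NaH (2.5 equiv), diallyl carbonate, THF, reflux; then aq. HCl
Reagents that add atoms: diallyl carbonate C=CCOC(=O)OCC=C
Why: Claisen-type C-acylation under equilibrating conditions places the ester on the less hindered α-carbon remote from the methyl group (the other regioisomer suffers allylic strain in its enolate); the bought stereocentre is untouched and C1 is a labile, enolised centre.

Step 5
Reactants: 9 allyl (1RS,4R)-4-methyl-2-oxocyclohexane-1-carboxylate; 7 2-[3,5-bis(allyloxy)-4-methylphenyl]-N-methoxy-N-methylacetamide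
Product: 11 allyl (1RS,3R,4R)-3-{[3,5-bis(allyloxy)-4-methylphenyl]acetyl}-4-methyl-2-oxocyclohexane-1-carboxylate, via dilithium dianion 10 (not isolated)
Conditions: 9 (2.0 equiv), LiN(iPr)2 (4.2 equiv), THF, −78 to 0 °C; then 7 (1.0 equiv), −78 to 0 °C; aq. NH4Cl
Reagents that add atoms: none
Why: Huckin–Weiler γ-acylation, in which the dianion reacts at its only free α-carbon (next to the methyl-bearing carbon) with the Weinreb amide anti to the methyl group, so the new centre is trans to the bought one and is in any case epimerisable to that arrangement.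

Step 6
Reactants: 11 allyl (1RS,3R,4R)-3-{[3,5-bis(allyloxy)-4-methylphenyl]acetyl}-4-methyl-2-oxocyclohexane-1-carboxylate
Product: 13 (2S,3R)-2-[(3,5-dihydroxy-4-methylphenyl)acetyl]-3-methylcyclohexan-1-one (trans), via beta-keto acid 12 (not isolated)
Conditions: Pd(PPh3)4 (5 mol %), HCO2H, Et3N, THF, rt to 40 °C
Reagents that add atoms: none
Why: Tsuji–Trost deallylation with formate as hydride donor frees both phenols and the carboxylic acid under neutral conditions and the β-keto acid loses CO2; the centre between the two carbonyls equilibrates to the diequatorial trans arrangement dictated by the bought methyl centre.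

Step 7
Reactants: 13 (2S,3R)-2-[(3,5-dihydroxy-4-methylphenyl)acetyl]-3-methylcyclohexan-1-one
Product: 17 (7RS)-7-hydroxy-7-methyl-3-[(1R,2R)-2-methyl-6-oxocyclohexyl]-6H-isochromene-6,8(7H)-dione, via pyrylium trifluoroacetate 14 (not isolated), via aryloxy periodinane 15 (not isolated), via alkoxy iodane 16 (not isolated)
Conditions: HC(OEt)3, CF3CO2H, ClCH2CH2Cl, 0 °C to rt; evaporate; then 2-iodoxybenzoic acid (1.2 equiv), Bu4NI (5 mol %), CF3CO2H/ClCH2CH2Cl, rt; aq. Na2S2O3/NaHCO3
Reagents that add atoms: triethyl orthoformate CCOC(OCC)OCC; 2-iodoxybenzoic acid OI1(=O)OC(=O)c2ccccc12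
Why: Orthoformate C-formylation ortho to the side chain and cyclodehydration of the keto-aldehyde (2-benzopyrylium synthesis) close the pyran ring, then hydroxylative phenol dearomatisation follows, in which the ring A oxygen binds pentavalent iodine and the key C7–O bond forms by a [2,3]-sigmatropic oxygen shift (15 to 16) before hydrolysis; the planar cation gives no facial bias, so C7 forms as a near 1:1 epimer pair that is resolved as diastereomeric esters in step 12.

Step 8
Reactants: 18 (S)-2-methylbutan-1-ol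
Product: 19 (S)-2-methylbutanal
Conditions: NaOCl (1.1 equiv), 2,2,6,6-tetramethylpiperidin-1-oxyl (1 mol %), KBr (10 mol %), NaHCO3, CH2Cl2/H2O, 0 °C; used at once as a solution
Reagents that add atoms: none
Why: Anelli oxoammonium oxidation stops at the aldehyde and, being buffered and two-phase, does not epimerise the bought α-centre.

Step 9
Reactants: 19 (S)-2-methylbutanal
Product: 20 (3S,4R,5S)-3,5-dimethylhept-1-en-4-ol
Conditions: (E)-crotylboronic acid pinacol ester (1.2 equiv), toluene, −78 °C to rt, 24 h; then water; chromatography removes the minor 4,5-anti isomer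
Reagents that add atoms: (E)-crotylboronic acid pinacol ester C/C=C/CB1OC(C)(C)C(C)(C)O1
Why: Allylboration through a closed six-membered chair transition state, in which the E-geometry fixes the 3,4-anti pair and Felkin–Anh attack on the α-methyl aldehyde (the matched mode for E-crotylboronates, about 4–5:1 expected) sets the 4,5-syn relation to the bought centre.

Step 10
Reactants: 20 (3S,4R,5S)-3,5-dimethylhept-1-en-4-ol
Product: 21 tert-butyl{[(3S,4R,5S)-3,5-dimethylhept-1-en-4-yl]oxy}dimethylsilane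
Conditions: tBuMe2SiOSO2CF3, 2,6-lutidine, CH2Cl2, −78 to 0 °C
Reagents that add atoms: tert-butyldimethylsilyl triflate CC(C)(C)[Si](C)(C)OS(=O)(=O)C(F)(F)F
Why: Silylation of the hindered secondary alcohol with the silyl triflate and a non-nucleophilic base touches no stereocentre.

Step 11
Reactants: 21 tert-butyl{[(3S,4R,5S)-3,5-dimethylhept-1-en-4-yl]oxy}dimethylsilane
Product: 22 (2R,3R,4S)-3-[(tert-butyldimethylsilyl)oxy]-2,4-dimethylhexanoic acid
Conditions: RuCl3·xH2O (3 mol %), NaIO4 (4.1 equiv), CCl4/MeCN/H2O, rt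
Reagents that add atoms: sodium periodate [Na+].[O-]I(=O)(=O)=O; water O
Why: Sharpless ruthenium-catalysed oxidative cleavage turns the vinyl group into the carboxylic acid without enolising the new α-centre (its descriptor changes from S to R only because the priorities change).

Step 12
Reactants: 22 (2R,3R,4S)-3-[(tert-butyldimethylsilyl)oxy]-2,4-dimethylhexanoic acid; 17 (7RS)-7-hydroxy-7-methyl-3-[(1R,2R)-2-methyl-6-oxocyclohexyl]-6H-isochromene-6,8(7H)-dione
Product: 24 (7S)-7-methyl-3-[(1R,2R)-2-methyl-6-oxocyclohexyl]-6,8-dioxo-7,8-dihydro-6H-isochromen-7-yl (2R,3R,4S)-3-[(tert-butyldimethylsilyl)oxy]-2,4-dimethylhexanoate, via mixed anhydride 23 (not isolated)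
Conditions: 22 (1.5 equiv), 2,4,6-trichlorobenzoyl chloride, Et3N, toluene, rt; then 17, 4-(dimethylamino)pyridine (3 equiv), toluene, 40 °C; silica gel chromatography separates the (7S) ester from its (7R) epimer
Reagents that add atoms: none
Why: Yamaguchi esterification through the mixed anhydride and the acylpyridinium acylates the tertiary alcohol without forming a ketene, so C2' is kept; no new stereocentre is made and the two C7 epimers are now diastereomeric esters, of which the (7S) one is isolated.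

Step 13
Reactants: 24 (7S)-7-methyl-3-[(1R,2R)-2-methyl-6-oxocyclohexyl]-6,8-dioxo-7,8-dihydro-6H-isochromen-7-yl (2R,3R,4S)-3-[(tert-butyldimethylsilyl)oxy]-2,4-dimethylhexanoate
Product: 25 Muyocopronone B
Conditions: HF·pyridine, THF/pyridine, 0 °C to rt
Reagents that add atoms: none
Why: Fluoride-driven Si–O cleavage under buffered acidic conditions frees the C3' hydroxyl without β-elimination, acyl migration or attack on the azaphilone, and no stereocentre is touched.

## Compound list

1 | 3,5-dihydroxy-4-methylbenzoic acid | Cc1c(O)cc(C(=O)O)cc1O | starting material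
2 | allyl 3,5-bis(allyloxy)-4-methylbenzoate | C=CCOC(=O)c1cc(OCC=C)c(C)c(OCC=C)c1 | intermediate
3 | 3,5-bis(allyloxy)-4-methylbenzoic acid | C=CCOc1cc(C(=O)O)cc(OCC=C)c1C | intermediate
4 | 3,5-bis(allyloxy)-4-methylbenzoyl chloride | C=CCOc1cc(C(=O)Cl)cc(OCC=C)c1C | intermediate
5 | 1-[3,5-bis(allyloxy)-4-methylphenyl]-2-diazoethan-1-one | C=CCOc1cc(C(=O)C=[N+]=[N-])cc(OCC=C)c1C | intermediate
6 | 2-[3,5-bis(allyloxy)-4-methylphenyl]ethen-1-one (arylketene) | C=CCOc1cc(C=C=O)cc(OCC=C)c1C | intermediate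
7 | 2-[3,5-bis(allyloxy)-4-methylphenyl]-N-methoxy-N-methylacetamide | C=CCOc1cc(CC(=O)N(C)OC)cc(OCC=C)c1C | intermediate
8 | (R)-3-methylcyclohexan-1-one | C[C@@H]1CCCC(=O)C1 | starting material
9 | allyl (1RS,4R)-4-methyl-2-oxocyclohexane-1-carboxylate | C[C@@H]1CCC(C(=O)OCC=C)C(=O)C1 | intermediate
10 | dilithium dianion of 9 (ester enolate plus ketone enolate towards C3, 4R) | [Li+].[Li+].C=CCOC([O-])=C1CC[C@@H](C)C=C1[O-] | intermediate
11 | allyl (1RS,3R,4R)-3-{[3,5-bis(allyloxy)-4-methylphenyl]acetyl}-4-methyl-2-oxocyclohexane-1-carboxylate (acyl trans to methyl) | C=CCOc1cc(CC(=O)[C@@H]2C(=O)C(C(=O)OCC=C)CC[C@H]2C)cc(OCC=C)c1C | intermediate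
12 | (1RS,3R,4R)-3-[(3,5-dihydroxy-4-methylphenyl)acetyl]-4-methyl-2-oxocyclohexane-1-carboxylic acid | Cc1c(O)cc(CC(=O)[C@@H]2C(=O)C(C(=O)O)CC[C@H]2C)cc1O | intermediate
13 | (2S,3R)-2-[(3,5-dihydroxy-4-methylphenyl)acetyl]-3-methylcyclohexan-1-one (trans, largely enolised) | Cc1c(O)cc(CC(=O)[C@@H]2C(=O)CCC[C@H]2C)cc1O | intermediate
14 | 6,8-dihydroxy-7-methyl-3-[(1R,2R)-2-methyl-6-oxocyclohexyl]isochromenylium trifluoroacetate | Cc1c(O)cc2cc([C@@H]3C(=O)CCC[C@H]3C)[o+]cc2c1O.[O-]C(=O)C(F)(F)F | intermediate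
15 | 1-({7-methyl-3-[(1R,2R)-2-methyl-6-oxocyclohexyl]-6-oxo-6H-isochromen-8-yl}oxy)-1-oxo-1λ5,2-benziodoxol-3(1H)-one (aryloxy periodinane) | CC1=C(OI2(=O)OC(=O)c3ccccc23)C4=COC([C@@H]5C(=O)CCC[C@H]5C)=CC4=CC1=O | intermediate
16 | 1-({(7RS)-7-methyl-3-[(1R,2R)-2-methyl-6-oxocyclohexyl]-6,8-dioxo-7,8-dihydro-6H-isochromen-7-yl}oxy)-1,2-benziodoxol-3(1H)-one (alkoxy iodane, trivalent iodine) | CC1(OI2OC(=O)c3ccccc23)C(=O)C=C4C=C([C@@H]5C(=O)CCC[C@H]5C)OC=C4C1=O | intermediate
17 | (7RS)-7-hydroxy-7-methyl-3-[(1R,2R)-2-methyl-6-oxocyclohexyl]-6H-isochromene-6,8(7H)-dione (1:1 C7 epimers) | CC1(O)C(=O)C=C2C=C([C@@H]3C(=O)CCC[C@H]3C)OC=C2C1=O | intermediate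
18 | (S)-2-methylbutan-1-ol | CC[C@H](C)CO | starting material
19 | (S)-2-methylbutanal | CC[C@H](C)C=O | intermediate
20 | (3S,4R,5S)-3,5-dimethylhept-1-en-4-ol (3,4-anti, 4,5-syn) | CC[C@H](C)[C@@H](O)[C@@H](C)C=C | intermediate
21 | tert-butyl{[(3S,4R,5S)-3,5-dimethylhept-1-en-4-yl]oxy}dimethylsilane | CC[C@H](C)[C@@H](O[Si](C)(C)C(C)(C)C)[C@@H](C)C=C | intermediate
22 | (2R,3R,4S)-3-[(tert-butyldimethylsilyl)oxy]-2,4-dimethylhexanoic acid | CC[C@H](C)[C@@H](O[Si](C)(C)C(C)(C)C)[C@@H](C)C(=O)O | intermediate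
23 | (2R,3R,4S)-3-[(tert-butyldimethylsilyl)oxy]-2,4-dimethylhexanoic 2,4,6-trichlorobenzoic anhydride | CC[C@H](C)[C@@H](O[Si](C)(C)C(C)(C)C)[C@@H](C)C(=O)OC(=O)c1c(Cl)cc(Cl)cc1Cl | intermediate
24 | (7S)-7-methyl-3-[(1R,2R)-2-methyl-6-oxocyclohexyl]-6,8-dioxo-7,8-dihydro-6H-isochromen-7-yl (2R,3R,4S)-3-[(tert-butyldimethylsilyl)oxy]-2,4-dimethylhexanoate | CC[C@H](C)[C@@H](O[Si](C)(C)C(C)(C)C)[C@@H](C)C(=O)O[C@@]1(C)C(=O)C=C2C=C([C@@H]3C(=O)CCC[C@H]3C)OC=C2C1=O | intermediate
25 | Muyocopronone B, (7S)-7-methyl-3-[(1R,2R)-2-methyl-6-oxocyclohexyl]-6,8-dioxo-7,8-dihydro-6H-isochromen-7-yl (2R,3R,4S)-3-hydroxy-2,4-dimethylhexanoate | CC[C@H](C)[C@@H](O)[C@@H](C)C(=O)O[C@@]1(C)C(=O)C=C2C=C([C@@H]3C(=O)CCC[C@H]3C)OC=C2C1=O | target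

## Step count and risks

Total steps: 13. Longest linear sequence: 8 (steps 1, 2, 3, 5, 6, 7, 12, 13).

Step 5 (γ-acylation of the dianion). The risk is proton transfer from the benzylic CH2 of 7 to the dianion and slow attack next to the methyl-bearing carbon. The fallback sets out from 7 and comes back at 13. The unwanted α-position is blocked by the isopropylidene group of bought (R)-(+)-pulegone instead of an ester. Its kinetic cross-conjugated lithium enolate (LiN(iPr)2, THF, −78 °C) is acylated by 7 to give the 2-acyl pulegone F1. Retro-aldol loss of acetone (aq. HCl, dioxane, 90 °C) gives the diallyl diketone F2, and Pd(PPh3)4/HCO2H/Et3N as in step 6 gives 13.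

Step 7 (formylation, pyrylium closure, dearomatisation). The risk is that, before formylation, the electron-rich ring attacks the ring ketone under acid (cyclodehydration to a phenanthrenol). The fallback sets out from 7 and comes back at 14. The aldehyde carbon is installed before the diketone exists: Vilsmeier–Haack formylation (POCl3, DMF) gives the formyl Weinreb amide F3, which is protected as the dimethyl acetal F4 (HC(OMe)3, pyridinium p-toluenesulfonate, MeOH). Acylation of dianion 10 as in step 5 gives the acetal keto ester F5, and deallylation–decarboxylation as in step 6 gives the resorcinol keto acetal F6. CF3CO2H in ClCH2CH2Cl then unmasks the aldehyde, which closes at once to pyrylium 14, oxidised as in step 7.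

Step 12 (esterification). The risk is acylation of a hindered tertiary alcohol by an α,β-branched acid, where a slow coupling invites C2' epimerisation. The fallback sets out from 13 and 22 and comes back at 24. A phenol is acylated instead of the tertiary alcohol: 22 and excess 13 with N-ethyl-N'-(3-dimethylaminopropyl)carbodiimide hydrochloride and 4-(dimethylamino)pyridine in CH2Cl2 give the mono aryl ester F7. HC(OEt)3/CF3CO2H gives the acyloxy pyrylium salt F8 (its 8-O-acyl regioisomer behaves alike). 2-Iodoxybenzoic acid then hydroxylates C7 through the remaining free phenol, and the neighbouring aryl ester moves to the new tertiary hydroxyl (1,2 O-to-O acyl shift, driven by loss of the pyrylium charge) to give 24 and its C7 epimer, separated as in step 12. This cascade is unprecedented for this system.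

Further compounds

F1 | step 5 | (2R,3R)-2-{[3,5-bis(allyloxy)-4-methylphenyl]acetyl}-3-methyl-6-(propan-2-ylidene)cyclohexan-1-one | C=CCOc1cc(CC(=O)[C@@H]2C(=O)C(=C(C)C)CC[C@H]2C)cc(OCC=C)c1C
F2 | step 5 | (2S,3R)-2-{[3,5-bis(allyloxy)-4-methylphenyl]acetyl}-3-methylcyclohexan-1-one | C=CCOc1cc(CC(=O)[C@@H]2C(=O)CCC[C@H]2C)cc(OCC=C)c1C
F3 | step 7 | 2-[3,5-bis(allyloxy)-2-formyl-4-methylphenyl]-N-methoxy-N-methylacetamide | C=CCOc1cc(CC(=O)N(C)OC)c(C=O)c(OCC=C)c1C
F4 | step 7 | 2-[3,5-bis(allyloxy)-2-(dimethoxymethyl)-4-methylphenyl]-N-methoxy-N-methylacetamide | C=CCOc1cc(CC(=O)N(C)OC)c(C(OC)OC)c(OCC=C)c1C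
F5 | step 7 | allyl (1RS,3R,4R)-3-{[3,5-bis(allyloxy)-2-(dimethoxymethyl)-4-methylphenyl]acetyl}-4-methyl-2-oxocyclohexane-1-carboxylate | C=CCOc1cc(CC(=O)[C@@H]2C(=O)C(C(=O)OCC=C)CC[C@H]2C)c(C(OC)OC)c(OCC=C)c1C
F6 | step 7 | (2S,3R)-2-{[2-(dimethoxymethyl)-3,5-dihydroxy-4-methylphenyl]acetyl}-3-methylcyclohexan-1-one | Cc1c(O)cc(CC(=O)[C@@H]2C(=O)CCC[C@H]2C)c(C(OC)OC)c1O
F7 | step 12 | 3-hydroxy-2-methyl-5-{2-[(1S,2R)-2-methyl-6-oxocyclohexyl]-2-oxoethyl}phenyl (2R,3R,4S)-3-[(tert-butyldimethylsilyl)oxy]-2,4-dimethylhexanoate | CC[C@H](C)[C@@H](O[Si](C)(C)C(C)(C)C)[C@@H](C)C(=O)Oc1cc(CC(=O)[C@@H]2C(=O)CCC[C@H]2C)cc(O)c1C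
F8 | step 12 | 6-{[(2R,3R,4S)-3-[(tert-butyldimethylsilyl)oxy]-2,4-dimethylhexanoyl]oxy}-8-hydroxy-7-methyl-3-[(1R,2R)-2-methyl-6-oxocyclohexyl]isochromenylium trifluoroacetate | CC[C@H](C)[C@@H](O[Si](C)(C)C(C)(C)C)[C@@H](C)C(=O)Oc1cc2cc([C@@H]3C(=O)CCC[C@H]3C)[o+]cc2c(O)c1C.[O-]C(=O)C(F)(F)F
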